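If you want the top of E in a new flask before any fit, start from the ceiling the charges set. Each E holds two J, so E can reach, as a fraction of the X charged, the J charge over twice the X charge. Where that is below one, J is the limiting reagent, and this ceiling is the full mark of your scale, with no E at all as its zero.

| flask | X | J | remark | time |
|---|---|---|---|---|
| maple | 0.54 M | 0.80 M | run made earlier |  |
| alder | 1.2 M | 0.80 M | run made earlier |  |
| flask | 0.80 M | 0.800 M |  | 80 min |

- the moment within 80 min at which there is most E
- the amount of E, in percent of the X charged, at that time
- earliest time at which at least nineteen twentieths of that best amount are there, in min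
- latest time at which they still are, in min

| run | time / min | E / % | X / % |
|---|---|---|---|
| maple | 2.00 | 27.1 | 51.9 |
| maple | 6.00 | 44.8 | 41.2 |
| maple | 15.0 | 45.0 | 38.2 |
| maple | 50.0 | 33.9 | 35.6 |
| alder | 2.00 | 15.5 | 67.5 |
| alder | 6.00 | 21.3 | 67.3 |
| alder | 15.0 | 20.2 | 66.3 |
| alder | 50.0 | 15.3 | 66.0 |

(standard deviation of a reading: 0.5 percentage points)

Read the tables at their highest E. In maple the ceiling is 74.1% and the highest reading is 45.0%, a fraction 60.8% of it. In alder, with about twice the X, the ceiling is 33.3% and the highest reading is 21.3%, a fraction 63.9%. So the percentages differ widely, but the two fractions stand close. Their mean is the J share 62.3%, the fraction of the ceiling that E reaches at its top, read with the J charge held at 0.80 M and carrying the scatter of the readings.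

The flask has that J charge and a ceiling of 50.0%, so I expect about 31.2%.

Now the time column. At 2.00 min the runs stand at 60.2% and 72.8% of their highest readings, while at 15.0 min alder still holds 94.8% and maple has its highest. I take these over: the top between 6.00 min and 15.0 min, the window opening before 6.00 min and shutting near 15.0 min or later.

The forecast, which holds that the runs “fit a stepwise equilibrium”, gives 30.3% at 8 min, with the window from 4.8 min to 15 min.

The flask gives 32.8% at 8.19 min, with the window from 4.72 min to 15.6 min. That is 65.6% of its ceiling, somewhat above the J share.

    X + J ⇌ G + Q (K = 0.840, k = 0.0120 M⁻¹ s⁻¹)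
    Q + J ⇌ G + E (K = 16.0, k = 0.0250 M⁻¹ s⁻¹)
    G + E → Z (k = 3.50 × 10⁻⁴ M⁻¹ s⁻¹)

In the flask at 80.0 min, Q + J and G + E relax, both ways together, with a half-life of 2.52 min, shorter than the 80 min allowed, while the whole flask has a mode of half-life 67.6 min, longer. E is then made at 0.244 times the rate at which it is used up, and it stands at 17.4% beside 23.8% of Z. A neighbouring flask with 1.4 M of X has a ceiling of 28.6%, so the J share gives 17.8%; computed, its best is 18.7%.

All runs were computed with constants of no real substance; noise was put on by code.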